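**Retrosynthetic overview**
1. Spirocaesalmin ← spiro enol lactone 27 by bromohydrin formation and lactol closure (the inversion puts the epoxide oxygen syn to C14). Rings C and D and the C13 spiro centre ← intramolecular α-alkylation of a butenolide dienolate by a C7/C14 cyclic sulfate (C13–C14 bond).
2. C8–C14 ← anti boron aldol of the ring-B C7 ketone with methyl glyoxylate; the butenolide ← peracid oxidation of a 2-silylfuran; 7β-OH ← chelation-controlled reduction.
3. Ring A ← C4–C5 bond: the tertiary C4 radical, made by hydrogen-atom transfer (MHAT) to an isopropenyl group, adds to the ring-B C5 ketone. This runs in one pot after a three-component coupling (enone 5, furylmethyl Grignard, 4-methylpent-4-enal) that makes C9–C11 and C10–C1.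
4. Enabling feature: the gem-dimethyl carbon C4 is bonded directly to the tertiary carbinol C5, which is shared by rings A and B and flanked by quaternary C10; the 1α-oxygen is 1,3-diaxial to 5α-OH on ring A.
5. Ring order: B (from (S)-carvone) → A (key step) → butenolide → C and D together (spiro-alkylation) → epoxide.

Key step: step 7

Remark: cassane numbering is used (C12 lactone carbonyl, C13 spiro carbon, C14 ester-bearing carbon, C15/C16 epoxide carbons); α/β refer to the usual drawing with the C10 methyl β.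
Remark: (S)-carvone, furan-3-ylmethanol, 4-methylpent-4-en-1-ol and methyl glyoxylate are taken as commercial; adduct 14 in step 7 is a stable β-hydroxy ketone and can be isolated without changing the chemistry.

**Route**

Step 1
Reactants: 1 (S)-(+)-carvone
Product: 3 (1S)-4-methyl-5-oxocyclohex-3-en-1-yl acetate, via methoxy hydroperoxide 2 (not isolated)
Conditions: O3 (1 equiv), CH2Cl2/MeOH, −78 °C; then Ac2O, Et3N, DMAP (cat.), 0 → 40 °C
Reagents that add atoms: ozone, [O-][O+]=O
Why: Ozone cleaves only the electron-rich 1,1-disubstituted alkene, methanol traps the carbonyl oxide as 2, and its peracetate undergoes Criegee rearrangement with retention at the migrating ring carbon, so the (S) C–C bond becomes the C–O bond of 3.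

Step 2
Reactants: 3 (1S)-4-methyl-5-oxocyclohex-3-en-1-yl acetate
Product: 4 (5S)-5-hydroxy-2-methylcyclohex-2-en-1-one
Conditions: K2CO3 (cat.), MeOH, 0 °C
Reagents that add atoms: none
Why: Catalytic transesterification removes the secondary acetate; low temperature and substoichiometric base are chosen to suppress β-elimination to the cresol, and the stereocentre is not touched.

Step 3
Reactants: 4 (5S)-5-hydroxy-2-methylcyclohex-2-en-1-one
Product: 5 (5S)-5-[(tert-butyldimethylsilyl)oxy]-2-methylcyclohex-2-en-1-one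
Conditions: t-BuMe2SiCl, imidazole, DMF, rt
Reagents that add atoms: tert-butyldimethylsilyl chloride, CC(C)(C)[Si](C)(C)Cl
Why: Standard imidazole-promoted silylation of a secondary alcohol gives a base-stable ether that later directs the conjugate addition.

Step 4
Reactants: 6 furan-3-ylmethanol
Product: 8 [2-(trimethylsilyl)furan-3-yl]methanol, via bis-silyl ether 7 (not isolated)
Conditions: n-BuLi (2.2 equiv), THF, −78 → 0 °C; Me3SiCl (2.2 equiv), −78 °C → rt; dilute aqueous citric acid work-up
Reagents that add atoms: chlorotrimethylsilane, C[Si](C)(C)Cl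
Why: The lithium alkoxide directs the second lithiation to the adjacent furan C2 (directed ortho-metalation); the dianion is silylated on C and O, and the labile O–Si bond is hydrolysed on work-up.

Step 5
Reactants: 8 [2-(trimethylsilyl)furan-3-yl]methanol
Product: 9 [3-(chloromethyl)furan-2-yl]trimethylsilane
Conditions: PPh3, N-chlorosuccinimide, CH2Cl2, 0 °C
Reagents that add atoms: N-chlorosuccinimide, O=C1CCC(=O)N1Cl
Why: Appel-type chlorination under neutral conditions avoids the acid that would protodesilylate or polymerise the furan.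

Step 6
Reactants: 10 4-methylpent-4-en-1-ol
Product: 11 4-methylpent-4-enal
Conditions: TEMPO (cat.), PhI(OAc)2, CH2Cl2, rt
Reagents that add atoms: none
Why: Oxoammonium oxidation stops at the aldehyde and leaves the 1,1-disubstituted alkene untouched.

Step 7
Reactants: 5 (5S)-5-[(tert-butyldimethylsilyl)oxy]-2-methylcyclohex-2-en-1-one; 9 [3-(chloromethyl)furan-2-yl]trimethylsilane; 11 4-methylpent-4-enal
Product: 15 7α-(tert-butyldimethylsilyloxy)-4,4,10β-trimethyl-9β-{[2-(trimethylsilyl)furan-3-yl]methyl}-trans-decalin-1α,5α-diol, via Grignard reagent 12 (not isolated), via magnesium enolate 13 (not isolated), via aldol adduct 14 (not isolated)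
Conditions: 9, Mg, THF, 0 °C; 5, CuBr·SMe2 (5 mol %), THF, −78 → −40 °C; 11, −78 °C; AcOH (2 equiv), −78 °C; then EtOH, Fe(acac)3 (0.5 equiv), PhSiH3 (3 equiv), 60 °C
Reagents that add atoms: none
Why: The copper-catalysed 1,4-addition of 12 to 5 occurs anti to the 7-silyloxy group (sets C9) and gives the tetrasubstituted magnesium enolate 13 regiospecifically; 13 adds to 11 on the face anti to the new C9 substituent through a closed chair transition state (methyl cis to the enolate oxygen, so 1-OH and the C10 methyl end syn in the zigzag sense), setting C10 and C1 (conjugate addition–aldol three-component coupling). After AcOH buffering, the iron hydride formed from Fe(acac)3 and PhSiH3 transfers a hydrogen atom to the CH2 terminus of the isopropenyl group (MHAT), and the tertiary C4 radical adds to the C5 carbonyl carbon, the alkoxy radical being reduced and protonated; the closest known reaction type is the HAT-initiated radical cyclization of alkene-tethered ketones to tertiary bicyclic alcohols. Ring A is closed by the C4–C5 bond in the 6-exo-trig mode through a chair in which the C1 arm is equatorial on ring B and C4 attacks C5 equatorially. The new C5 centre is controlled by the C10/C1 pair: only the trans-decalin chair lets the 1α-hydroxyl hydrogen-bond to the developing C5 oxygen (1,3-diaxial), whereas axial attack is blocked by the axial 7α-silyloxy group and the ring-flipped chair by 1,3-diaxial O1/C6 and O5/C11 contacts. The step needs chemoselectivity of the C4 radical for the ketone over the silylfuran (secured by the 6-exo geometry, the furan being out of reach) and trans A/B diastereoselectivity (secured as described).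

Step 8
Reactants: 15 the 1α,5α-diol from step 7
Product: 16 1α-acetoxy-7α-(tert-butyldimethylsilyloxy)-4,4,10β-trimethyl-9β-{[2-(trimethylsilyl)furan-3-yl]methyl}-trans-decalin-5α-ol
Conditions: Ac2O, Et3N, DMAP, CH2Cl2, rt → 40 °C
Reagents that add atoms: acetic anhydride, CC(=O)OC(C)=O
Why: DMAP-catalysed acylation takes the secondary 1α-OH only, because the tertiary 5α-OH lies between two quaternary carbons.

Step 9
Reactants: 16 the 1α-acetate
Product: 17 1α-acetoxy-4,4,10β-trimethyl-9β-{[2-(trimethylsilyl)furan-3-yl]methyl}-trans-decalin-5α,7α-diol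
Conditions: Bu4NF, AcOH, THF, rt
Reagents that add atoms: none
Why: Buffered fluoride cleaves the O–Si bond; the furan C–Si bond and the acetate should survive at room temperature.

Step 10
Reactants: 17 the 5α,7α-diol
Product: 18 1α-acetoxy-5α-hydroxy-4,4,10β-trimethyl-9β-{[2-(trimethylsilyl)furan-3-yl]methyl}-trans-decalin-7-one
Conditions: Dess–Martin periodinane, pyridine, CH2Cl2, 0 °C → rt
Reagents that add atoms: none
Why: Dess–Martin oxidation converts the only secondary alcohol into the C7 ketone under buffered, non-basic conditions that avoid retro-aldol cleavage of the β-hydroxy ketone.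

Step 11
Reactants: 18 the C7 ketone; 19 methyl glyoxylate
Product: 20 methyl (2S)-2-hydroxy-2-(1α-acetoxy-5α-hydroxy-4,4,10β-trimethyl-7-oxo-9β-{[2-(trimethylsilyl)furan-3-yl]methyl}-trans-decalin-8α-yl)acetate (8β-H)
Conditions: (c-C6H11)2BCl, Et3N, Et2O, −78 → 0 °C; 19, −78 °C; then MeOH, pH 7 buffer, H2O2, 0 °C
Reagents that add atoms: none
Why: Boron-mediated aldol reaction: the chloroborane enolizes only the ketone, toward the less hindered C8, and the (E)-enolate reacts through a Zimmerman–Traxler chair to give the anti aldol (sets C14); the aldehyde enters C8 from the α face because the β-axial path is 1,3-diaxial to the C10 methyl, so the new chain is equatorial (8β-H).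

Step 12
Reactants: 20 the anti aldol
Product: 21 methyl (2S)-2-hydroxy-2-(1α-acetoxy-5α,7β-dihydroxy-4,4,10β-trimethyl-9β-{[2-(trimethylsilyl)furan-3-yl]methyl}-trans-decalin-8α-yl)acetate
Conditions: Et2BOMe, NaBH4, THF/MeOH 4:1, −78 °C; then AcOH, MeOH
Reagents that add atoms: none
Why: Narasaka–Prasad reduction: the less hindered secondary carbinol forms the boron chelate with the C7 ketone, and external axial hydride delivery gives the syn-1,3-diol, which is the equatorial 7β-alcohol.

Step 13
Reactants: 21 the silylfuran diol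
Product: 22 methyl (2S)-2-hydroxy-2-{1α-acetoxy-5α,7β-dihydroxy-4,4,10β-trimethyl-9β-[(2-oxo-2,5-dihydrofuran-3-yl)methyl]-trans-decalin-8α-yl}acetate
Conditions: CH3CO3H, NaOAc, CH2Cl2, 0 °C → rt; then Et3N
Reagents that add atoms: peracetic acid, CC(=O)OO
Why: Peracid oxidation of a 2-silylfuran puts the carbonyl regiospecifically on the carbon that carried silicon (attack at the silylated position, 1,2-silyl shift, loss of silicon), and Et3N moves the double bond into conjugation to give the α-substituted butenolide.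

Step 14
Reactants: 22 the butenolide diol
Product: 24 the 7β,14-cyclic sulfate of 22, via cyclic sulfite 23 (not isolated)
Conditions: SOCl2, Et3N, CH2Cl2, −20 °C; then RuCl3·xH2O (cat.), NaIO4, MeCN/H2O, 0 °C
Reagents that add atoms: thionyl chloride, O=S(Cl)Cl; sodium periodate, [Na+].[O-]I(=O)(=O)=O
Why: The syn-1,3-diol closes a six-membered cyclic sulfite that catalytic RuO4 oxidises to the sulfate; the trans-fused ring holds the ester equatorial and the C14–O bond antiperiplanar to C8–C9, while the hindered tertiary 5-OH does not react.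

Step 15
Reactants: 24 the cyclic sulfate
Product: 26 7-O-deacetyl-15,16-deepoxy-15,16-didehydrospirocaesalmin (spiro enol lactone with free 7β-OH), via potassium sulfate monoester 25 (not isolated)
Conditions: KN(SiMe3)2 (1.1 equiv), 18-crown-6, THF, −78 → −20 °C; then H2SO4 (cat.), H2O (2 equiv), THF, rt
Reagents that add atoms: none
Why: Intramolecular C-alkylation of the butenolide dienolate at its α-carbon (the only position that reaches C14, 5-exo-tet) opens the cyclic sulfate with inversion, which turns the anti-aldol centre into the 14β-ester; C13 is set by the dienolate face, the enolate oxygen of the crown-separated ion pair turning away from the ester so that C12 ends trans to it; mild acid then hydrolyses the sulfate monoester.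

Step 16
Reactants: 26 the 7β-hydroxy spiro enol lactone
Product: 27 15,16-deepoxy-15,16-didehydrospirocaesalmin
Conditions: Ac2O, pyridine, DMAP (cat.), CH2Cl2, rt
Reagents that add atoms: acetic anhydride, CC(=O)OC(C)=O
Why: Acylation of the equatorial 7β-OH; the tertiary 5α-OH is inert and the enol lactone should survive these mild conditions.

Step 17
Reactants: 27 the diacetate enol lactone
Product: 29 spirocaesalmin, via bromo lactol 28 (not isolated)
Conditions: N-bromosuccinimide, THF/H2O, 0 °C; then K2CO3, 0 °C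
Reagents that add atoms: water, O
Why: Bromohydrin formation on the enol lactone followed by intramolecular displacement, as in the classical closure of 1,2-anhydro sugars from 2-O-sulfonyl lactols: Br+ adds to C15 from the open face (anti to C14 and its ester), water adds to C16, and the lactol alkoxide displaces bromide with inversion, which places the epoxide oxygen syn to C14 as the target requires.

**Compound list**
1 | (S)-(+)-carvone | CC1=CC[C@H](C(C)=C)CC1=O | starting material
2 | (5S)-5-(1-hydroperoxy-1-methoxyethyl)-2-methylcyclohex-2-en-1-one | CC1=CC[C@H](C(C)(OC)OO)CC1=O | intermediate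
3 | (1S)-4-methyl-5-oxocyclohex-3-en-1-yl acetate | CC1=CC[C@H](OC(C)=O)CC1=O | intermediate
4 | (5S)-5-hydroxy-2-methylcyclohex-2-en-1-one | CC1=CC[C@H](O)CC1=O | intermediate
5 | (5S)-5-[(tert-butyldimethylsilyl)oxy]-2-methylcyclohex-2-en-1-one | CC1=CC[C@H](O[Si](C)(C)C(C)(C)C)CC1=O | intermediate
6 | furan-3-ylmethanol | OCc1ccoc1 | starting material
7 | trimethyl{[2-(trimethylsilyl)furan-3-yl]methoxy}silane | C[Si](C)(C)OCc1ccoc1[Si](C)(C)C | intermediate
8 | [2-(trimethylsilyl)furan-3-yl]methanol | OCc1ccoc1[Si](C)(C)C | intermediate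
9 | [3-(chloromethyl)furan-2-yl]trimethylsilane | ClCc1ccoc1[Si](C)(C)C | intermediate
10 | 4-methylpent-4-en-1-ol | CC(=C)CCCO | starting material
11 | 4-methylpent-4-enal | CC(=C)CCC=O | intermediate
12 | {[2-(trimethylsilyl)furan-3-yl]methyl}magnesium chloride | Cl[Mg]Cc1ccoc1[Si](C)(C)C | intermediate
13 | chloromagnesium enolate (C5=C10) formed from 5 by anti 1,4-addition | CC1=C(O[Mg]Cl)C[C@@H](O[Si](C)(C)C(C)(C)C)C[C@@H]1Cc1ccoc1[Si](C)(C)C | intermediate
14 | (2S,3S,5S)-5-[(tert-butyldimethylsilyl)oxy]-2-[(1S)-1-hydroxy-4-methylpent-4-en-1-yl]-2-methyl-3-{[2-(trimethylsilyl)furan-3-yl]methyl}cyclohexan-1-one | C=C(C)CC[C@H](O)[C@@]1(C)C(=O)C[C@@H](O[Si](C)(C)C(C)(C)C)C[C@@H]1Cc1ccoc1[Si](C)(C)C | intermediate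
15 | 7α-(tert-butyldimethylsilyloxy)-4,4,10β-trimethyl-9β-{[2-(trimethylsilyl)furan-3-yl]methyl}-trans-decalin-1α,5α-diol | C1[C@H](O[Si](C)(C)C(C)(C)C)C[C@@]2(O)C(C)(C)CC[C@H](O)[C@]2(C)[C@H]1Cc1ccoc1[Si](C)(C)C | intermediate
16 | 1α-acetate of 15 | C1[C@H](O[Si](C)(C)C(C)(C)C)C[C@@]2(O)C(C)(C)CC[C@H](OC(C)=O)[C@]2(C)[C@H]1Cc1ccoc1[Si](C)(C)C | intermediate
17 | 1α-acetoxy-5α,7α-diol | C1[C@H](O)C[C@@]2(O)C(C)(C)CC[C@H](OC(C)=O)[C@]2(C)[C@H]1Cc1ccoc1[Si](C)(C)C | intermediate
18 | 1α-acetoxy-5α-hydroxy-7-ketone | C1C(=O)C[C@@]2(O)C(C)(C)CC[C@H](OC(C)=O)[C@]2(C)[C@H]1Cc1ccoc1[Si](C)(C)C | intermediate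
19 | methyl glyoxylate | COC(=O)C=O | starting material
20 | anti aldol, methyl (2S)-2-hydroxyacetate on C8α of 18 | COC(=O)[C@@H](O)[C@@H]1C(=O)C[C@@]2(O)C(C)(C)CC[C@H](OC(C)=O)[C@]2(C)[C@H]1Cc1ccoc1[Si](C)(C)C | intermediate
21 | 7β,14-diol (silylfuran) | COC(=O)[C@@H](O)[C@@H]1[C@@H](O)C[C@@]2(O)C(C)(C)CC[C@H](OC(C)=O)[C@]2(C)[C@H]1Cc1ccoc1[Si](C)(C)C | intermediate
22 | 7β,14-diol (α-substituted butenolide) | COC(=O)[C@@H](O)[C@@H]1[C@@H](O)C[C@@]2(O)C(C)(C)CC[C@H](OC(C)=O)[C@]2(C)[C@H]1CC1=CCOC1=O | intermediate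
23 | 7β,14-cyclic sulfite of 22 (mixture at sulfur) | COC(=O)[C@H]1OS(=O)O[C@H]2C[C@@]3(O)C(C)(C)CC[C@H](OC(C)=O)[C@]3(C)[C@@H](CC4=CCOC4=O)[C@H]12 | intermediate
24 | 7β,14-cyclic sulfate of 22 | COC(=O)[C@H]1OS(=O)(=O)O[C@H]2C[C@@]3(O)C(C)(C)CC[C@H](OC(C)=O)[C@]3(C)[C@@H](CC4=CCOC4=O)[C@H]12 | intermediate
25 | potassium 7β-sulfate of spiro enol lactone 26 | COC(=O)[C@H]1[C@@H]2[C@@H](OS(=O)(=O)[O-])C[C@@]3(O)C(C)(C)CC[C@H](OC(C)=O)[C@]3(C)[C@H]2C[C@]12C(=O)OC=C2.[K+] | intermediate
26 | 7-O-deacetyl-15,16-deepoxy-15,16-didehydrospirocaesalmin | COC(=O)[C@H]1[C@@H]2[C@@H](O)C[C@@]3(O)C(C)(C)CC[C@H](OC(C)=O)[C@]3(C)[C@H]2C[C@]12C(=O)OC=C2 | intermediate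
27 | 15,16-deepoxy-15,16-didehydrospirocaesalmin | COC(=O)[C@H]1[C@@H]2[C@@H](OC(C)=O)C[C@@]3(O)C(C)(C)CC[C@H](OC(C)=O)[C@]3(C)[C@H]2C[C@]12C(=O)OC=C2 | intermediate
28 | 15-bromo-16-hydroxy lactol (Br anti to C14, OH syn to C14) | COC(=O)[C@H]1[C@@H]2[C@@H](OC(C)=O)C[C@@]3(O)C(C)(C)CC[C@H](OC(C)=O)[C@]3(C)[C@H]2C[C@]12C(=O)O[C@H](O)[C@H]2Br | intermediate
29 | spirocaesalmin | COC(=O)[C@H]1[C@@H]2[C@@H](OC(C)=O)C[C@@]3(O)C(C)(C)CC[C@H](OC(C)=O)[C@]3(C)[C@H]2C[C@]12C(=O)O[C@@H]1O[C@@H]12 | target

**Step count and risks**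
Total steps: 17. Longest linear sequence: 14 steps (steps 1–3, then 7–17).

Most likely to fail:

Step 15. What may go wrong: base-induced elimination of the cyclic sulfate or attack at sulfur outruns C-alkylation, or C14 epimerises before ring closure and control at C13 is lost. The fallback sets out from 22 and comes back at 27. Trimethyl orthoacetate with pyridinium tosylate should give the cyclic orthoacetate F7, and acetyl bromide in the same flask should open it at the ester-activated carbon with inversion to give the 7β-acetoxy-14-bromo ester F8. Cs2CO3 with Bu4NBr in DMF should then equilibrate the two C14 bromides by halide exchange while the butenolide dienolate alkylates at its α-carbon through the less hindered transition state (ester turned away from C7), giving 27 directly and making step 16 unnecessary.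

Step 17. What may go wrong: the bromo lactol opens to the bromo aldehyde carboxylate and is hydrolysed instead of closing the epoxide. The fallback sets out from 27 and comes back at 29. Dimethyldioxirane in acetone should epoxidise the enol lactone from its open face to give the 15,16-diepimeric epoxide F9. MgBr2·OEt2 should open it at the acylal carbon to give the 16-bromo-15-hydroxy lactone F10, and Dess–Martin oxidation should give the 16-bromo-15-ketone F11. NaBH4 at −78 °C should deliver hydride to C15 from the open face, so that the resulting alkoxide sits syn to C14 and closes onto C16 with loss of bromide to give 29.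

Step 7. What may go wrong: poor facial selectivity at C5 during the radical closure (the cis-fused 5-epimer forms alongside 15). The fallback sets out from 14 (that is, from the C5-epimeric product mixture of step 7) and comes back at 18; it fixes C5 by epoxide reduction instead of in the ring closure. The closure should give 15 together with its 5-epimer F1. Acetylation as in step 8 should give 16 together with the 5-epimeric acetate F2, and Burgess reagent should dehydrate both to the single Δ5-alkene F3, since C6 carries the only β-hydrogens. Bu4NF/AcOH should give the allylic alcohol F4, MnO2 the Δ5-en-7-one F5, and t-BuOOH/DBU the 5α,6α-epoxy ketone F6 (attack anti to the C10 methyl). SmI2 in THF/MeOH at −90 °C should cleave the α C–O bond to return the 5α-hydroxy-7-ketone 18.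

**Further compounds**
F1 | step 7 | 5-epimer of 15 (cis-fused 5β-ol) | C1[C@H](O[Si](C)(C)C(C)(C)C)C[C@]2(O)C(C)(C)CC[C@H](O)[C@]2(C)[C@H]1Cc1ccoc1[Si](C)(C)C
F2 | step 7 | 5-epimer of 16 | C1[C@H](O[Si](C)(C)C(C)(C)C)C[C@]2(O)C(C)(C)CC[C@H](OC(C)=O)[C@]2(C)[C@H]1Cc1ccoc1[Si](C)(C)C
F3 | step 7 | Δ5-alkene, 1α-acetoxy-7α-silyloxy | C1[C@H](O[Si](C)(C)C(C)(C)C)C=C2C(C)(C)CC[C@H](OC(C)=O)[C@]2(C)[C@H]1Cc1ccoc1[Si](C)(C)C
F4 | step 7 | Δ5-en-7α-ol | C1[C@H](O)C=C2C(C)(C)CC[C@H](OC(C)=O)[C@]2(C)[C@H]1Cc1ccoc1[Si](C)(C)C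
F5 | step 7 | Δ5-en-7-one | C1C(=O)C=C2C(C)(C)CC[C@H](OC(C)=O)[C@]2(C)[C@H]1Cc1ccoc1[Si](C)(C)C
F6 | step 7 | 5α,6α-epoxy-7-ketone | C1C(=O)[C@@H]2O[C@@]23C(C)(C)CC[C@H](OC(C)=O)[C@]3(C)[C@H]1Cc1ccoc1[Si](C)(C)C
F7 | step 15 | 7β,14-cyclic orthoacetate of 22 | COC(=O)[C@H]1OC(C)(OC)O[C@H]2C[C@@]3(O)C(C)(C)CC[C@H](OC(C)=O)[C@]3(C)[C@@H](CC4=CCOC4=O)[C@H]12
F8 | step 15 | 7β-acetoxy-14-bromo ester | COC(=O)[C@H](Br)[C@@H]1[C@@H](OC(C)=O)C[C@@]2(O)C(C)(C)CC[C@H](OC(C)=O)[C@]2(C)[C@H]1CC1=CCOC1=O
F9 | step 17 | 15,16-diepi-spirocaesalmin (epoxide anti to C14) | COC(=O)[C@H]1[C@@H]2[C@@H](OC(C)=O)C[C@@]3(O)C(C)(C)CC[C@H](OC(C)=O)[C@]3(C)[C@H]2C[C@]12C(=O)O[C@H]1O[C@H]12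
F10 | step 17 | 16-bromo-15-hydroxy lactone | COC(=O)[C@H]1[C@@H]2[C@@H](OC(C)=O)C[C@@]3(O)C(C)(C)CC[C@H](OC(C)=O)[C@]3(C)[C@H]2C[C@]12C(=O)OC(Br)[C@H]2O
F11 | step 17 | 16-bromo-15-oxo lactone | COC(=O)[C@H]1[C@@H]2[C@@H](OC(C)=O)C[C@@]3(O)C(C)(C)CC[C@H](OC(C)=O)[C@]3(C)[C@H]2C[C@]12C(=O)OC(Br)C2=O
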